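The target is disconnected at the two ring C–CH3 bonds. In a single operation, methyl radicals generated by silver-catalysed peroxodisulfate decarboxylation of acetic acid add to C6–H of quinone rings A and B, the only ring C–H each ring has (flanked by C1=O and C5–OMe), forming both C6–CH3 bonds. The precursor is the des-methyl bis(2-hydroxy-5-methoxy-1,4-benzoquinone) whose C3 positions are joined by a (CH2)13 tether. Keeping C6 unsubstituted until the end lets acid distinguish the C2 methoxy (beside the chain) from the C5 methoxy (beside C6–H) in the earlier bis(2,5-dimethoxyquinone), assembled from 1,2,4,5-tetramethoxybenzene and 1,13-dibromotridecane.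

Key step: step 6

Remarks on the chemistry:
- Ring numbering used throughout (rings A and B are identical): C1=O, C2–O (beside the chain), C3–chain, C4=O, C5–OMe, C6–H (C6–CH3 in the target).
- Assumption: the target is the symmetrical, achiral compound with a saturated unbranched (CH2)13 tether, as the SMILES shows; no stereocentre occurs in the main route.
- Every step acts on two identical, electronically isolated termini; the half-converted species arises by the same reaction and is not numbered separately.

Step 1
Reactants: 1 tridecanedioic acid
Product: 2 tridecane-1,13-diol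
Conditions: LiAlH4, THF, 0 °C to reflux; then H2O, aq. NaOH (Fieser work-up)
Reagents that add atoms: none
Why: Hydride reduction of both carboxylic acids to primary alcohols by LiAlH4, with no other reducible group in the substrate.

Step 2
Reactants: 2 tridecane-1,13-diol
Product: 3 1,13-dibromotridecane
Conditions: CBr4, PPh3, CH2Cl2, 0 °C to rt
Reagents that add atoms: carbon tetrabromide, BrC(Br)(Br)Br
Why: Appel reaction, in which each primary hydroxyl is activated as an alkoxyphosphonium ion and displaced by bromide in an SN2 step that an unhindered primary carbon undergoes cleanly.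

Step 3
Reactants: 4 1,2,4,5-tetramethoxybenzene; 3 1,13-dibromotridecane
Product: 6 1,13-bis(2,3,5,6-tetramethoxyphenyl)tridecane, via 2,3,5,6-tetramethoxyphenyllithium 5 (not isolated)
Conditions: 4 (3 equiv), n-BuLi (2.6 equiv), THF, 0 °C to rt; then 3 (1 equiv), DMPU, 0 °C to rt
Reagents that add atoms: none
Why: Directed ortho-metalation removes the ring proton flanked by two methoxy groups, and the aryllithium, kept in excess over the dibromide and activated by DMPU, should displace both primary bromides by SN2 alkylation, a known behaviour of this lithiated arene with long-chain bromides.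

Step 4
Reactants: 6 1,13-bis(2,3,5,6-tetramethoxyphenyl)tridecane
Product: 7 3,3'-(tridecane-1,13-diyl)bis(2,5-dimethoxycyclohexa-2,5-diene-1,4-dione)
Conditions: (NH4)2Ce(NO3)6 (5 equiv), MeCN/CH2Cl2/H2O, 0 °C to rt
Reagents that add atoms: water, O
Why: Oxidative demethylation by tetravalent cerium (one-electron oxidation of the electron-rich arene, attack of water, loss of methanol) gives the para-quinone, and since both para pairs of methoxy groups lead to the same constitution, each ring can only become the 2,5-dimethoxy-3-alkyl-1,4-benzoquinone.

Step 5
Reactants: 7 3,3'-(tridecane-1,13-diyl)bis(2,5-dimethoxycyclohexa-2,5-diene-1,4-dione)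
Product: 8 3,3'-(tridecane-1,13-diyl)bis(2-hydroxy-5-methoxycyclohexa-2,5-diene-1,4-dione)
Conditions: 70% aq. HClO4, 1,4-dioxane, rt
Reagents that add atoms: water, O
Why: Acid-catalysed addition–elimination of water at a vinylogous methyl ester, in which the C2 methoxy, twisted out of conjugation by the chain at C3, is exchanged for hydroxyl while the planar C5 methoxy beside C6–H is kept, the selectivity known for perchloric acid hydrolysis of 3-alkyl-2,5-dimethoxy-1,4-benzoquinones.

Step 6
Reactants: 8 3,3'-(tridecane-1,13-diyl)bis(2-hydroxy-5-methoxycyclohexa-2,5-diene-1,4-dione); 9 acetic acid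
Product: 10 3,3'-(tridecane-1,13-diyl)bis(2-hydroxy-5-methoxy-6-methylcyclohexa-2,5-diene-1,4-dione) (CNP0110425.0)
Conditions: AgNO3 (cat.), (NH4)2S2O8 (excess, in portions), AcOH/MeCN/H2O, 70 °C
Reagents that add atoms: acetic acid (9), CC(=O)O
Why: Jacobsen–Torssell (Minisci-type) radical alkylation of a quinone: peroxodisulfate oxidises monovalent silver to divalent silver, which oxidises acetic acid to the acetoxyl radical; loss of CO2 gives a methyl radical that adds to C6 of each ring, and the adduct radical at C5 (bearing OMe, next to C4=O) is oxidised and loses the C6 proton to restore the quinone. The closest known reactions are the AgNO3/peroxodisulfate decarboxylative alkylation of 2-hydroxy-1,4-naphthoquinone and the methylation of 1,4-naphthoquinone with acetic acid. No ring is closed and no stereocentre is created. The step needs site selectivity and twofold conversion: C6–H is the only ring C–H of each ring, the nucleophilic methyl radical prefers the electron-poor quinone carbon to hydrogen abstraction from the chain, and a methylated ring offers no further addition site. Acetic acid as cosolvent in large excess and portionwise oxidant should drive both rings to completion while the acidic medium keeps the hydroxyquinone protonated.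

Compound list
1 | tridecanedioic acid | OC(=O)CCCCCCCCCCCC(=O)O | starting material
2 | tridecane-1,13-diol | OCCCCCCCCCCCCCO | intermediate
3 | 1,13-dibromotridecane | BrCCCCCCCCCCCCCBr | intermediate
4 | 1,2,4,5-tetramethoxybenzene | COc1cc(OC)c(OC)cc1OC | starting material
5 | 2,3,5,6-tetramethoxyphenyllithium (formed in the flask, not isolated) | [Li]c1c(OC)c(OC)cc(OC)c1OC | intermediate
6 | 1,13-bis(2,3,5,6-tetramethoxyphenyl)tridecane | COc1cc(OC)c(OC)c(CCCCCCCCCCCCCc2c(OC)c(OC)cc(OC)c2OC)c1OC | intermediate
7 | 3,3'-(tridecane-1,13-diyl)bis(2,5-dimethoxycyclohexa-2,5-diene-1,4-dione) | COC1=CC(=O)C(OC)=C(CCCCCCCCCCCCCC2=C(OC)C(=O)C=C(OC)C2=O)C1=O | intermediate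
8 | 3,3'-(tridecane-1,13-diyl)bis(2-hydroxy-5-methoxycyclohexa-2,5-diene-1,4-dione) | COC1=CC(=O)C(O)=C(CCCCCCCCCCCCCC2=C(O)C(=O)C=C(OC)C2=O)C1=O | intermediate
9 | acetic acid | CC(=O)O | starting material
10 | 3,3'-(tridecane-1,13-diyl)bis(2-hydroxy-5-methoxy-6-methylcyclohexa-2,5-diene-1,4-dione), CNP0110425.0 | COC1=C(C)C(=O)C(O)=C(CCCCCCCCCCCCCC2=C(O)C(=O)C(C)=C(OC)C2=O)C1=O | target

Total step count: 6
Longest linear sequence: 6 steps (1 → 2 → 3 → 6 → 7 → 8 → 10)

Steps most likely to fail

Step 6. The free hydroxyquinone may be degraded oxidatively by sulfate radical anion or divalent silver, and the second methylation may stall because the lipophilic substrate leaves the aqueous phase. The fallback replaces radical methylation by anionic methylation and sets out from 8. Reduction with Na2S2O4 in THF/H2O under argon should give the air-sensitive 1,13-bis(2,3,6-trihydroxy-5-methoxyphenyl)tridecane F1. Immediate protection with MOMCl and NaH in DMF should give 1,13-bis[5-methoxy-2,3,6-tris(methoxymethoxy)phenyl]tridecane F2. Directed ortho-metalation with n-BuLi/TMEDA in THF at the single aryl C–H of each ring (between OMOM and OMe), followed by MeI, should give 1,13-bis[5-methoxy-4-methyl-2,3,6-tris(methoxymethoxy)phenyl]tridecane F3. HCl in MeOH should remove the acetals to give 1,13-bis(2,3,6-trihydroxy-5-methoxy-4-methylphenyl)tridecane F4, which is oxidised by stirring in air (or with FeCl3) to the hydroxy-para-quinone, returning to the route at 10.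

Step 5. Regiocontrol between the two methoxy groups may be lost, or hydrolysis may run on to the dihydroxyquinone. The fallback replaces selective cleavage by exhaustive cleavage and selective re-methylation, and sets out from 7. Aqueous NaOH in EtOH at reflux, then acidification with HCl, should give 3,3'-(tridecane-1,13-diyl)bis(2,5-dihydroxycyclohexa-2,5-diene-1,4-dione) F5. Vinylogous Fischer esterification in MeOH with catalytic H2SO4 should then methylate only the unhindered oxygen flanked by C6–H, under steric and thermodynamic control, returning to the route at 8.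

Step 3. Alkylation may be eroded by E2 elimination of the bromide, by halogen–lithium exchange, and by proton transfer from product 6 to the aryllithium followed by over-alkylation. The fallback forms the aryl–carbon bonds by carbonyl addition and deoxygenation and sets out from 2. Swern oxidation ((COCl)2, DMSO, Et3N, CH2Cl2, −78 °C) should give tridecanedial F6. Addition of F6 to aryllithium 5 in THF at −78 °C should give 1,13-bis(2,3,5,6-tetramethoxyphenyl)tridecane-1,13-diol F7, as a mixture of stereoisomers that is of no consequence. Ionic hydrogenation with Et3SiH and CF3CO2H in CH2Cl2 should remove both benzylic hydroxyls, returning to the route at 6.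

Further compounds
F1 | step 6 | 1,13-bis(2,3,6-trihydroxy-5-methoxyphenyl)tridecane | COc1cc(O)c(O)c(CCCCCCCCCCCCCc2c(O)c(O)cc(OC)c2O)c1O
F2 | step 6 | 1,13-bis[5-methoxy-2,3,6-tris(methoxymethoxy)phenyl]tridecane | COCOc1c(CCCCCCCCCCCCCc2c(OCOC)c(OCOC)cc(OC)c2OCOC)c(OCOC)c(OC)cc1OCOC
F3 | step 6 | 1,13-bis[5-methoxy-4-methyl-2,3,6-tris(methoxymethoxy)phenyl]tridecane | COCOc1c(CCCCCCCCCCCCCc2c(OCOC)c(OCOC)c(C)c(OC)c2OCOC)c(OCOC)c(OC)c(C)c1OCOC
F4 | step 6 | 1,13-bis(2,3,6-trihydroxy-5-methoxy-4-methylphenyl)tridecane | COc1c(C)c(O)c(O)c(CCCCCCCCCCCCCc2c(O)c(O)c(C)c(OC)c2O)c1O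
F5 | step 5 | 3,3'-(tridecane-1,13-diyl)bis(2,5-dihydroxycyclohexa-2,5-diene-1,4-dione) | OC1=CC(=O)C(O)=C(CCCCCCCCCCCCCC2=C(O)C(=O)C=C(O)C2=O)C1=O
F6 | step 3 | tridecanedial | O=CCCCCCCCCCCCCC=O
F7 | step 3 | 1,13-bis(2,3,5,6-tetramethoxyphenyl)tridecane-1,13-diol (mixture of stereoisomers) | COc1cc(OC)c(OC)c(C(O)CCCCCCCCCCCC(O)c2c(OC)c(OC)cc(OC)c2OC)c1OC
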